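In a one-step world starting material would become target and stop, and the share of target would be 100%. These flasks have a second use for reagent.

common to all: free catalyst 10 mol%; second catalyst 11 mol%; time 80 s

| run | starting material | reagent | remark |
|---|---|---|---|
| cedar | 0.40 M | 1.00 equiv (fed, over 50 s) | all else is in the flask from the start; the feed brings no volume worth counting |
| larch | 0.40 M (fed, over 12 s) | 1.00 equiv | all else is in the flask from the start; the feed brings no volume worth counting |
| maple | 0.40 M | 1.00 equiv (in portions, 2, over 50 s) | first portion at the start, last at 50 s |
| elm | 0.40 M | 1.00 equiv | everything together at the start |
| alder | 0.40 M (fed, over 50 s) | 1.00 equiv | all else is in the flask from the start; the feed brings no volume worth counting |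

    reagent + target → over-reaction product (k1 = 0.069 M⁻¹ s⁻¹)
    starting material + free catalyst ⇌ free catalyst + intermediate (K2 = 2.3, k2 = 0.68 M⁻¹ s⁻¹)
    reagent + second catalyst + intermediate → second catalyst + target (k3 = 17 M⁻² s⁻¹)

1. the flask that comes out highest in share of target in target plus over-reaction product, or "all alike" when all lie within 1.5 percentage points (cedar / larch / maple / elm / alder / all alike)
2. share of target in target plus over-reaction product at the end, cedar
3. share of target in target plus over-reaction product at the end, larch
4. share of target in target plus over-reaction product at the end, maple
5. share of target in target plus over-reaction product at the end, elm
6. share of target in target plus over-reaction product at the end, alder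

Reagent makes target from intermediate, and it also destroys target. As charged in elm, intermediate has a half-life of 2.3 s by reagent, far shorter than the 25 s of starting material by the forward catalyst step. That comparison holds for the charged reagent and weakens as reagent falls, but as an estimate I let the catalyst step supply target throughout and ignore its way back. Target's own half-life against reagent, as charged in elm, is about that of starting material, 25 s. Their ratio is the burn number, a selectivity factor:

D = (over-reaction constant × c(reagent)) / (forward catalyst constant × c(free catalyst)) = 1.01

It says how fast reagent burns target compared with how fast new target is supplied. Let τ be the fraction of the charge that has passed through to target, and s the share. Taking supply and reagent as steady, a rough estimate, I write: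

s = (1 − e^(−Dτ)) / (Dτ)

Reagent, charged equal to starting material, pays once for target made and again for target burnt, and I set the sum equal to its charge:

τ(2 − s) = 1

Trying s = 0.7 gives τ = 0.769 and s = 69.4%. That is my figure for elm, and for larch and alder too, which hold the whole reagent charge from the start. For cedar and maple I take reagent at half its charge, so D/2, and the same lines give 0.507 and s = 81.2%.

One number cannot separate those two. Maple's first portion goes in when c(target) is zero, while cedar's reagent arrives as target grows, so I rank maple first, on judgement.

The forecast chose cedar, with 82% for cedar, 69.5% for larch, 80% for maple, 70% for elm and 68% for alder, on the grounds of “holding reagent back while the intermediate builds”.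

The simulation puts maple highest: cedar 77.1%, larch 70.3%, maple 79.4%, elm 70.2%, alder 68.9%.

Halving D gave maple 81.2%, which is 1.8 percentage points above the flask. The neighbour is maple with 40 mol% of free catalyst, which cuts D by the ratio of loadings, so with the half-charge reagent it becomes 0.127. The same lines then give s = 94.2%. The flask rises, as D says, but to 84.9%, which is 9.3 points below that figure, and it ends with 69.1% of target and 6.45% of starting material.

The constants come from no measurement; the flask was simulated.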